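**Assumption:** the SMILES is read as (5S,8R), i.e. the 5‑(5‑phenylpentyl) and 8‑OMe groups are cis. Methyl (R)‑glycidate (serine‑derived) is the purchased chiral material, and 7‑phenylhept‑1‑yne is made rather than bought. The route is a paper design; no step has been run.

## Retrosynthetic overview

1. Waltherione H ⇐ face‑selective hydrogenation of the C5=C6 alkene of a 7,8‑dihydroquinolin‑4‑one; C5 is set by the C8‑OMe centre.
2. Carbocycle (formed last) ⇐ 6‑endo hydroarylation of a pendant alkyne by the pyridinone C–H, forming C4a–C5.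
3. N‑Methoxy‑4‑pyridinone ⇐ O→N exchange (MeONH2) on a γ‑pyrone.
4. γ‑Pyrone (heterocycle, formed first) ⇐ key hetero‑Diels–Alder [4+2] of an α‑oxoketene (from an acyl Meldrum's acid) with the silyl enol ether of methoxyacetone.
5. α‑Methoxy acid ⇐ methyl (R)‑glycidate (C8 stereocentre) + 7‑phenylhept‑1‑yne by alkynylalane epoxide opening.

## Route

**Step 1**
Reactants: 1, (5‑bromopentyl)benzene; 2, lithium acetylide–ethylenediamine complex
Product: 3, 7‑phenylhept‑1‑yne
Conditions: DMSO, rt
Reagents that add atoms: none beyond reactant 2 (supplies the two alkyne carbons)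
Why: SN2 alkylation of acetylide on a primary bromide gives the terminal alkyne.

**Step 2**
Reactants: 3, 7‑phenylhept‑1‑yne; 4, methyl (R)‑oxirane‑2‑carboxylate (methyl (R)‑glycidate)
Product: 5, methyl (R)‑2‑hydroxy‑10‑phenyldec‑4‑ynoate
Conditions: 3, n‑BuLi, PhMe, 0 °C; Et2AlCl; then 4, 0 °C → rt
Reagents that add atoms: none (both partners are numbered reactants)
Why: Alkynylalane epoxide opening occurs by SN2 at the terminal CH2 (chelation to epoxide/ester), so the purchased (R) centre is untouched and becomes C8 of the target.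

**Step 3**
Reactants: 5, methyl (R)‑2‑hydroxy‑10‑phenyldec‑4‑ynoate
Product: 6, methyl (R)‑2‑methoxy‑10‑phenyldec‑4‑ynoate
Conditions: MeI, Ag2O, MeCN, rt, dark
Reagents that add atoms: iodomethane, CI
Why: Purdie O‑methylation under neutral conditions alkylates the hydroxyl without enolising the α‑stereocentre.

**Step 4**
Reactants: 6, methyl (R)‑2‑methoxy‑10‑phenyldec‑4‑ynoate
Product: 7, (R)‑2‑methoxy‑10‑phenyldec‑4‑ynoic acid
Conditions: LiOH·H2O, THF/H2O, 0 °C; then H3O+
Reagents that add atoms: lithium hydroxide/water, [Li+].[OH-] / O (source of the acid OH oxygen)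
Why: Mild saponification at 0 °C cleaves the methyl ester without epimerising the α‑alkoxy centre.

**Step 5**
Reactants: 7, (R)‑2‑methoxy‑10‑phenyldec‑4‑ynoic acid; 8, Meldrum's acid (2,2‑dimethyl‑1,3‑dioxane‑4,6‑dione)
Product: 9, 5‑[(2R)‑1‑hydroxy‑2‑methoxy‑10‑phenyldec‑4‑yn‑1‑ylidene]‑2,2‑dimethyl‑1,3‑dioxane‑4,6‑dione (enolised acyl Meldrum's acid)
Conditions: DCC, DMAP, CH2Cl2, 0 °C → rt
Reagents that add atoms: none beyond reactant 8
Why: Carbodiimide/DMAP C‑acylation of Meldrum's acid gives the enolised adduct, a neutral thermal precursor of the α‑oxoketene, without touching the stereocentre.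

**Step 6**
Reactants: 10, methoxyacetone (1‑methoxypropan‑2‑one)
Product: 11, (Z)‑tert‑butyl[(1‑methoxyprop‑1‑en‑2‑yl)oxy]dimethylsilane (either alkene geometry is usable)
Conditions: TBSOTf, Et3N, CH2Cl2, 0 °C → rt (equilibrating)
Reagents that add atoms: tert‑butyldimethylsilyl triflate, CC(C)(C)[Si](C)(C)OS(=O)(=O)C(F)(F)F
Why: Soft enolisation under thermodynamic control should place the enol ether on the more acidic, methoxy‑bearing carbon.

**Step 7 (key step)**
Reactants: 9, acyl Meldrum's acid; 11, silyl enol ether (3 equiv)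
Product: 12, 3‑methoxy‑6‑[(1R)‑1‑methoxy‑9‑phenylnon‑3‑yn‑1‑yl]‑2‑methyl‑4H‑pyran‑4‑one
Conditions: PhMe, 90 °C (–acetone, –CO2); then TsOH·H2O (cat.), THF, rt
Reagents that add atoms: none beyond reactant 11 (supplies C2‑Me and C3‑OMe; TBSOH is lost)
Why: Retro‑[4+2] of the acyl Meldrum's acid releases an α‑oxoketene that undergoes an inverse‑demand hetero‑Diels–Alder [4+2] with the enol ether (ketene carbon to the CH(OMe) terminus, acyl oxygen to the siloxy carbon), and acid‑promoted loss of TBSOH gives the γ‑pyrone; the vinyl‑ether version of this is a known γ‑pyrone synthesis, and the stereocentre is not involved.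

**Step 8**
Reactants: 12, γ‑pyrone
Product: 13, 1,3‑dimethoxy‑6‑[(1R)‑1‑methoxy‑9‑phenylnon‑3‑yn‑1‑yl]‑2‑methylpyridin‑4(1H)‑one
Conditions: MeONH2·HCl, pyridine, EtOH, 80 °C
Reagents that add atoms: O‑methylhydroxylamine hydrochloride, CON.Cl
Why: Pyranone‑to‑pyridinone exchange (conjugate addition, ring opening, recyclisation, dehydration) with the α‑effect amine installs N–OMe under weakly basic conditions that should leave the adjacent ether centre intact.

**Step 9**
Reactants: 13, alkynyl N‑methoxypyridinone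
Product: 14, (8R)‑1,3,8‑trimethoxy‑2‑methyl‑5‑(5‑phenylpentyl)‑7,8‑dihydroquinolin‑4(1H)‑one
Conditions: [JohnPhosAu(MeCN)]SbF6 (5 mol %), DCE, 50 °C
Reagents that add atoms: none
Why: Au(I)‑catalysed 6‑endo‑dig intramolecular hydroarylation: the enaminone‑type ring carbon attacks the distal alkyne carbon, closing the carbocycle with a C5=C6 alkene under non‑acidic conditions that should not eliminate the C8 ether.

**Step 10**
Reactants: 14, 7,8‑dihydroquinolinone
Product: 15, waltherione H, (5S,8R)‑1,3,8‑trimethoxy‑2‑methyl‑5‑(5‑phenylpentyl)‑5,6,7,8‑tetrahydroquinolin‑4(1H)‑one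
Conditions: H2 (1 atm), 10 % Pd/C, EtOAc, rt
Reagents that add atoms: none (H2 only)
Why: Heterogeneous syn‑hydrogenation; A(1,3) strain with N–OMe should force the C8‑OMe pseudoaxial and block that face, so hydrogen adds anti to OMe and the side chain ends cis to it, giving 5S.

## Compound list

1 | (5‑bromopentyl)benzene | BrCCCCCc1ccccc1 | starting material
2 | lithium acetylide–ethylenediamine complex | [Li]C#C.NCCN | starting material
3 | 7‑phenylhept‑1‑yne | C#CCCCCCc1ccccc1 | intermediate
4 | methyl (R)‑oxirane‑2‑carboxylate | COC(=O)[C@H]1CO1 | starting material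
5 | methyl (R)‑2‑hydroxy‑10‑phenyldec‑4‑ynoate | COC(=O)[C@H](O)CC#CCCCCCc1ccccc1 | intermediate
6 | methyl (R)‑2‑methoxy‑10‑phenyldec‑4‑ynoate | COC(=O)[C@H](OC)CC#CCCCCCc1ccccc1 | intermediate
7 | (R)‑2‑methoxy‑10‑phenyldec‑4‑ynoic acid | OC(=O)[C@H](OC)CC#CCCCCCc1ccccc1 | intermediate
8 | Meldrum's acid | CC1(C)OC(=O)CC(=O)O1 | starting material
9 | 5‑[(2R)‑1‑hydroxy‑2‑methoxy‑10‑phenyldec‑4‑yn‑1‑ylidene]‑2,2‑dimethyl‑1,3‑dioxane‑4,6‑dione | CC1(C)OC(=O)C(=C(O)[C@H](OC)CC#CCCCCCc2ccccc2)C(=O)O1 | intermediate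
10 | methoxyacetone | COCC(C)=O | starting material
11 | (Z)‑tert‑butyl[(1‑methoxyprop‑1‑en‑2‑yl)oxy]dimethylsilane | CO/C=C(/C)O[Si](C)(C)C(C)(C)C | intermediate
12 | 3‑methoxy‑6‑[(1R)‑1‑methoxy‑9‑phenylnon‑3‑yn‑1‑yl]‑2‑methyl‑4H‑pyran‑4‑one | COc1c(C)oc(cc1=O)[C@H](OC)CC#CCCCCCc1ccccc1 | intermediate
13 | 1,3‑dimethoxy‑6‑[(1R)‑1‑methoxy‑9‑phenylnon‑3‑yn‑1‑yl]‑2‑methylpyridin‑4(1H)‑one | COc1c(C)n(OC)c(cc1=O)[C@H](OC)CC#CCCCCCc1ccccc1 | intermediate
14 | (8R)‑1,3,8‑trimethoxy‑2‑methyl‑5‑(5‑phenylpentyl)‑7,8‑dihydroquinolin‑4(1H)‑one | COc1c(C)n(OC)c2c(c1=O)C(CCCCCc1ccccc1)=CC[C@H]2OC | intermediate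
15 | waltherione H, (5S,8R)‑1,3,8‑trimethoxy‑2‑methyl‑5‑(5‑phenylpentyl)‑5,6,7,8‑tetrahydroquinolin‑4(1H)‑one | COc1c(C)n(OC)c2c(c1=O)[C@@H](CCCCCc1ccccc1)CC[C@H]2OC | target

## Summary

Total steps: 10.
Longest linear sequence: 9 (steps 1, 2, 3, 4, 5, 7, 8, 9, 10); step 6 is a one‑step side branch.

Three steps most likely to fail, each with a fallback:

- **Step 10 (facial selectivity of the hydrogenation; also possible hydrogenolysis of the C8 ether or alkene migration).** Fallback: ionic hydrogenation (Et3SiH/TFA), where protonation at C6 gives a pyridinone‑stabilised C5 cation and hydride adds axially, anti to the pseudoaxial OMe. If the diastereomer ratio is still poor, use a hydroxyl‑directed homogeneous hydrogenation on the 8‑epi free alcohol (made from the enantiomeric glycidate), then Mitsunobu inversion at C8 and O‑methylation.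
- **Step 9 (6‑endo hydroarylation may compete with 5‑exo closure, ether participation or catalyst inhibition by the pyridinone).** Fallback: electrophilic iodocyclisation (ICl or I2/NaHCO3) to the 6‑iodo‑7,8‑dihydroquinolinone, with the C–I bond removed in the final hydrogenation (Pd/C, H2, Et3N).
- **Step 8 (O→N exchange at a 2,6‑disubstituted pyrone may be slow, and the ring‑opened intermediate could erode C8).** Fallback: exchange with NH2OH·HCl/NaOAc to the N‑hydroxypyridinone, then O‑methylate the N–OH (MeI, K2CO3).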